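**Retrosynthetic overview**
1. The strategy rests on the C5–C8 edge of the carbocycle (C4a, C5, C6, C7, C8, C8a) fused to the γ-pyranone: O5, O6 and O7 are all cis and Cl8 is trans to O7, which is the oxidation pattern of a 6-hydroxychromone dearomatised at C5.
2. C5–OH ⇐ C5 ketone (hydride anti to a 6,7-acetonide); C8–Cl and C7–OH ⇐ chloride opening at C8 of the 7,8-epoxide lying syn to O6.
3. Epoxide ⇐ vanadium-catalysed epoxidation of C7=C8 directed by the C6 carbinol of a 6-hydroxy-5,5-dimethoxy-5,6-dihydrochromone ⇐ CBS reduction of the ortho-quinone monoketal ⇐ PhI(OAc)2/MeOH oxidation of the 6-hydroxychromone.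
4. 6-Hydroxy-2-(arylethyl)chromone ⇐ hydrogenation of a 2-styrylchromone ⇐ 6-benzyloxy-2-methylchromone + MOM-protected isovanillin.
5. Ring order: γ-pyranone (step 2); carbocycle taken from the arene (dearomatised in step 6); oxirane (step 8, opened in step 9); temporary dioxolane (steps 10–13).

Key step: step 8

Remark: chromone numbering (O1, C2–C4, C4a, C5–C8, C8a) is used throughout and Ar = 4-methoxy-3-(methoxymethoxy)phenyl; the choice of the (S)-CBS catalyst assumes that the quaternary C5 ketal carbon is the larger flank of the C6 ketone.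

**Step 1**
Reactants: 1 2',5'-dihydroxyacetophenone
Product: 2 1-[5-(benzyloxy)-2-hydroxyphenyl]ethanone
Conditions: BnBr (1.05 equiv), K2CO3, acetone, reflux
Reagents that add atoms: benzyl bromide, BrCc1ccccc1
Why: Williamson ether synthesis; the 2'-hydroxyl is tied up in a hydrogen bond to the acetyl carbonyl, so with one equivalent of halide and a weak base only the 5'-phenoxide is alkylated.

**Step 2**
Reactants: 2 1-[5-(benzyloxy)-2-hydroxyphenyl]ethanone
Product: 4 6-(benzyloxy)-2-methyl-4H-chromen-4-one, via 1,3-diketone 3 (not isolated)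
Conditions: NaH (4 equiv), EtOAc (5 equiv), THF, reflux; AcOH quench; then AcOH, cat. H2SO4, 80 °C
Reagents that add atoms: ethyl acetate, CCOC(C)=O
Why: Crossed Claisen condensation of the phenoxide–enolate dianion with ethyl acetate gives the o-hydroxyaryl 1,3-diketone, and acid-catalysed cyclodehydration (phenol adds to the distal carbonyl, water is lost) closes the γ-pyranone, the aryl benzyl ether tolerating brief AcOH/H2SO4.

**Step 3**
Reactants: 5 isovanillin (3-hydroxy-4-methoxybenzaldehyde)
Product: 6 4-methoxy-3-(methoxymethoxy)benzaldehyde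
Conditions: MOMCl, i-Pr2NEt, CH2Cl2, 0 °C → rt
Reagents that add atoms: chloromethyl methyl ether, COCCl
Why: O-Alkylation of the phenol with an α-chloro ether (MOM protection), chosen because this acetal survives base, neutral hydrogenation, hypervalent iodine, borane and peroxide and leaves at the end with dilute acid.

**Step 4**
Reactants: 4 6-(benzyloxy)-2-methyl-4H-chromen-4-one; 6 4-methoxy-3-(methoxymethoxy)benzaldehyde
Product: 8 6-(benzyloxy)-2-[(E)-2-Ar-ethenyl]-4H-chromen-4-one, via aldol adduct 7 (not isolated)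
Conditions: NaOEt (2 equiv), EtOH, rt; AcOH quench
Reagents that add atoms: none
Why: Vinylogous aldol condensation: the 2-methyl protons are acidified through C2=C3–C4=O, the aldehyde cannot enolise, and E1cB loss of water from the aldol adduct gives the conjugated E-alkene as the thermodynamic isomer.

**Step 5**
Reactants: 8 6-(benzyloxy)-2-[(E)-2-Ar-ethenyl]-4H-chromen-4-one
Product: 10 6-hydroxy-2-(2-Ar-ethyl)-4H-chromen-4-one, via 6-benzyloxy-2-(arylethyl)chromone 9 (not isolated)
Conditions: H2 (1 atm), 10% Pd/C, EtOAc–EtOH, rt, stopped after uptake of 2 equiv H2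
Reagents that add atoms: none
Why: Heterogeneous catalytic hydrogenation saturates the styryl alkene and hydrogenolyses the benzyl ether in one operation, whereas the trisubstituted vinylogous-ester C2=C3 of the pyranone is reduced much more slowly and the MOM acetal is inert at neutral pH.

**Step 6**
Reactants: 10 6-hydroxy-2-(2-Ar-ethyl)-4H-chromen-4-one
Product: 12 5,5-dimethoxy-2-(2-Ar-ethyl)-4H-chromene-4,6(5H)-dione, via 6-hydroxy-5-methoxychromone 11 (not isolated)
Conditions: PhI(OAc)2 (2.3 equiv), MeOH, 0 °C → rt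
Reagents that add atoms: methanol, CO
Why: Hypervalent-iodine oxidative dearomatisation of a phenol to an ortho-quinone monoketal: the aryloxy-λ3-iodane is captured by methanol at C5, the only ortho or para site whose attack leaves the γ-pyranone intact (the counterpart of C1 in a 2-naphthol), the resulting guaiacol-type phenol is more electron-rich and is oxidised again with ipso capture at the methoxylated C5, and the ketal product cannot rearomatise by tautomerisation.

**Step 7**
Reactants: 12 5,5-dimethoxy-2-(2-Ar-ethyl)-4H-chromene-4,6(5H)-dione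
Product: 13 (6R)-6-hydroxy-5,5-dimethoxy-2-(2-Ar-ethyl)-5,6-dihydro-4H-chromen-4-one
Conditions: (S)-Me-CBS (20 mol%), BH3·SMe2 (0.7 equiv), THF, −30 °C; MeOH, then pH 7 buffer
Reagents that add atoms: none
Why: Corey–Bakshi–Shibata reduction: the oxazaborolidine–borane complex binds the C6 carbonyl oxygen at the lone pair on the side of the planar C7 vinyl carbon, away from the quaternary C5 ketal carbon, and delivers hydride intramolecularly in a 1,2-sense, which with the (S)-catalyst should give the 6R carbinol.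

**Step 8**
Reactants: 13 (6R)-6-hydroxy-5,5-dimethoxy-2-(2-Ar-ethyl)-5,6-dihydro-4H-chromen-4-one
Product: 14 (6R,7S,8S)-7,8-epoxy-6-hydroxy-5,5-dimethoxy-2-(2-Ar-ethyl)-5,6,7,8-tetrahydro-4H-chromen-4-one (oxirane oxygen cis to the C6 hydroxyl)
Conditions: VO(acac)2 (10 mol%), t-BuOOH (anhydrous in decane, 1.5 equiv), CH2Cl2, 0 °C → rt
Reagents that add atoms: tert-butyl hydroperoxide, CC(C)(C)OO
Why: t-BuOOH oxidises VO(acac)2 to a vanadium(V) species that takes up the C6 alkoxide and an η2-tert-butylperoxide, and the distal peroxo oxygen is then passed within this vanadate ester to the neighbouring C7=C8 bond, forming C7–O and C8–O in one concerted suprafacial step. The closest known reaction type is the vanadium-catalysed hydroxyl-directed syn epoxidation of cyclohex-2-en-1-ols and related cyclic allylic alcohols. The oxirane closes by this concerted [2+1] oxygen-atom transfer, so its cis fusion to the carbocycle is obligatory. C7 and C8 are both set by the C6 stereocentre, because the metal-bound oxidant tethered through O6 reaches only the alkene face syn to the hydroxyl, which should give 7S,8S from 6R. The step needs face selectivity and chemoselectivity (C7=C8 over the pyranone C2=C3 and the arene, epoxidation over carbinol oxidation); the allylic position of the only free hydroxyl secures both, the C5 dimethyl ketal blocks tautomerisation to a phenol and offers no second directing group, and the neutral anhydrous medium should hold back loss of methanol from C5.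

**Step 9**
Reactants: 14 (6R,7S,8S)-7,8-epoxy-6-hydroxy-5,5-dimethoxy-2-(2-Ar-ethyl)-5,6,7,8-tetrahydro-4H-chromen-4-one
Product: 15 (6R,7S,8R)-8-chloro-6,7-dihydroxy-5,5-dimethoxy-2-(2-Ar-ethyl)-5,6,7,8-tetrahydro-4H-chromen-4-one
Conditions: pyridinium chloride (3 equiv), CH2Cl2–MeCN, 0 °C → rt
Reagents that add atoms: pyridinium chloride, [Cl-].c1cc[nH+]cc1
Why: Acid-assisted SN2 opening of the epoxide by chloride (trans-diaxial, Fürst–Plattner): attack at C8, allylic to the pyranone C8a=C4a and remote from the inductively deactivating oxygens on C6 and C5, inverts C8 and puts chlorine anti to O7 (8R) while C7–O keeps its configuration, and the buffered pyridinium acid leaves the ketal and the MOM ether untouched.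

**Step 10**
Reactants: 15 (6R,7S,8R)-8-chloro-6,7-dihydroxy-5,5-dimethoxy-2-(2-Ar-ethyl)-5,6,7,8-tetrahydro-4H-chromen-4-one
Product: 16 (6R,7S,8R)-8-chloro-6,7-(isopropylidenedioxy)-5,5-dimethoxy-2-(2-Ar-ethyl)-5,6,7,8-tetrahydro-4H-chromen-4-one
Conditions: Me2C(OMe)2 (5 equiv), PPTS (10 mol%), CH2Cl2, rt
Reagents that add atoms: 2,2-dimethoxypropane, COC(C)(C)OC
Why: Acid-catalysed transketalisation (acetonide formation): the cis-6,7-diol closes a cis-fused 1,3-dioxolane, which masks O7 against epoxide re-formation under basic conditions and later shields the upper face of C5.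

**Step 11**
Reactants: 16 (6R,7S,8R)-8-chloro-6,7-(isopropylidenedioxy)-5,5-dimethoxy-2-(2-Ar-ethyl)-5,6,7,8-tetrahydro-4H-chromen-4-one
Product: 17 (6R,7S,8R)-8-chloro-6,7-(isopropylidenedioxy)-2-(2-Ar-ethyl)-7,8-dihydro-4H-chromene-4,5(6H)-dione
Conditions: PPTS (0.3 equiv), acetone containing 1% H2O, 50 °C
Reagents that add atoms: water, O
Why: Acid-catalysed ketal hydrolysis by exchange in acetone: the acyclic dimethyl ketal ionises to an oxocarbenium ion stabilised through C4a=C8a by O1 and is trapped by water, while the dioxolane is held in place by the mass action of the solvent acetone and the phenolic MOM ether is stable to pyridinium tosylate.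

**Step 12**
Reactants: 17 (6R,7S,8R)-8-chloro-6,7-(isopropylidenedioxy)-2-(2-Ar-ethyl)-7,8-dihydro-4H-chromene-4,5(6H)-dione
Product: 18 (5S,6S,7S,8R)-8-chloro-5-hydroxy-6,7-(isopropylidenedioxy)-2-(2-Ar-ethyl)-5,6,7,8-tetrahydro-4H-chromen-4-one
Conditions: NaBH4 (1.2 equiv), CeCl3·7H2O (1.2 equiv), MeOH, −78 °C; aq. NH4Cl
Reagents that add atoms: none
Why: Luche reduction (1,2-hydride addition): the C5 ketone, activated by its α-oxygen and less deactivated than the doubly vinylogous C4 pyranone carbonyl, is attacked from the convex face anti to the cis-fused dioxolane, which places the new hydroxyl cis to O6 (5S), while low temperature and cerium buffering suppress β-elimination of O7.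

**Step 13**
Reactants: 18 (5S,6S,7S,8R)-8-chloro-5-hydroxy-6,7-(isopropylidenedioxy)-2-(2-Ar-ethyl)-5,6,7,8-tetrahydro-4H-chromen-4-one
Product: 20 (5S,6S,7S,8R)-8-chloro-5,6,7-trihydroxy-2-[2-(3-hydroxy-4-methoxyphenyl)ethyl]-5,6,7,8-tetrahydro-4H-chromen-4-one, via MOM-protected tetrol 19 (not isolated)
Conditions: 3 M aq. HCl–THF (1:3), rt
Reagents that add atoms: none
Why: Acid-catalysed acetal hydrolysis removes the isopropylidene ketal and then the phenolic methoxymethyl ether, and no stereocentre is touched because only the acetal C–O bonds are broken, not the ring C–O bonds at C5–C7 or the C8–Cl bond.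

**Compound list**
1 | 2',5'-dihydroxyacetophenone | CC(=O)c1cc(O)ccc1O | starting material
2 | 1-[5-(benzyloxy)-2-hydroxyphenyl]ethanone | CC(=O)c1cc(OCc2ccccc2)ccc1O | intermediate
3 | 1-[5-(benzyloxy)-2-hydroxyphenyl]butane-1,3-dione | CC(=O)CC(=O)c1cc(OCc2ccccc2)ccc1O | intermediate
4 | 6-(benzyloxy)-2-methyl-4H-chromen-4-one | Cc1cc(=O)c2cc(OCc3ccccc3)ccc2o1 | intermediate
5 | isovanillin (3-hydroxy-4-methoxybenzaldehyde) | COc1ccc(C=O)cc1O | starting material
6 | 4-methoxy-3-(methoxymethoxy)benzaldehyde | COCOc1cc(C=O)ccc1OC | intermediate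
7 | 6-(benzyloxy)-2-[2-hydroxy-2-(4-methoxy-3-(methoxymethoxy)phenyl)ethyl]-4H-chromen-4-one (racemic aldol adduct) | COc1ccc(C(O)Cc2cc(=O)c3cc(OCc4ccccc4)ccc3o2)cc1OCOC | intermediate
8 | 6-(benzyloxy)-2-[(E)-2-(4-methoxy-3-(methoxymethoxy)phenyl)ethenyl]-4H-chromen-4-one | COc1ccc(/C=C/c2cc(=O)c3cc(OCc4ccccc4)ccc3o2)cc1OCOC | intermediate
9 | 6-(benzyloxy)-2-[2-(4-methoxy-3-(methoxymethoxy)phenyl)ethyl]-4H-chromen-4-one | COc1ccc(CCc2cc(=O)c3cc(OCc4ccccc4)ccc3o2)cc1OCOC | intermediate
10 | 6-hydroxy-2-[2-(4-methoxy-3-(methoxymethoxy)phenyl)ethyl]-4H-chromen-4-one | COc1ccc(CCc2cc(=O)c3cc(O)ccc3o2)cc1OCOC | intermediate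
11 | 6-hydroxy-5-methoxy-2-[2-(4-methoxy-3-(methoxymethoxy)phenyl)ethyl]-4H-chromen-4-one | COc1ccc(CCc2cc(=O)c3c(OC)c(O)ccc3o2)cc1OCOC | intermediate
12 | 5,5-dimethoxy-2-[2-(4-methoxy-3-(methoxymethoxy)phenyl)ethyl]-4H-chromene-4,6(5H)-dione | COc1ccc(CCc2cc(=O)c3c(o2)C=CC(=O)C3(OC)OC)cc1OCOC | intermediate
13 | (6R)-6-hydroxy-5,5-dimethoxy-2-[2-(4-methoxy-3-(methoxymethoxy)phenyl)ethyl]-5,6-dihydro-4H-chromen-4-one | COc1ccc(CCc2cc(=O)c3c(o2)C=C[C@@H](O)C3(OC)OC)cc1OCOC | intermediate
14 | (6R,7S,8S)-7,8-epoxy-6-hydroxy-5,5-dimethoxy-2-[2-(4-methoxy-3-(methoxymethoxy)phenyl)ethyl]-5,6,7,8-tetrahydro-4H-chromen-4-one | COc1ccc(CCc2cc(=O)c3c(o2)[C@@H](O4)[C@@H]4[C@@H](O)C3(OC)OC)cc1OCOC | intermediate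
15 | (6R,7S,8R)-8-chloro-6,7-dihydroxy-5,5-dimethoxy-2-[2-(4-methoxy-3-(methoxymethoxy)phenyl)ethyl]-5,6,7,8-tetrahydro-4H-chromen-4-one | COc1ccc(CCc2cc(=O)c3c(o2)[C@H](Cl)[C@@H](O)[C@@H](O)C3(OC)OC)cc1OCOC | intermediate
16 | (6R,7S,8R)-8-chloro-6,7-(isopropylidenedioxy)-5,5-dimethoxy-2-[2-(4-methoxy-3-(methoxymethoxy)phenyl)ethyl]-5,6,7,8-tetrahydro-4H-chromen-4-one | COc1ccc(CCc2cc(=O)c3c(o2)[C@H](Cl)[C@H]4OC(C)(C)O[C@H]4C3(OC)OC)cc1OCOC | intermediate
17 | (6R,7S,8R)-8-chloro-6,7-(isopropylidenedioxy)-2-[2-(4-methoxy-3-(methoxymethoxy)phenyl)ethyl]-7,8-dihydro-4H-chromene-4,5(6H)-dione | COc1ccc(CCc2cc(=O)c3c(o2)[C@H](Cl)[C@H]4OC(C)(C)O[C@H]4C3=O)cc1OCOC | intermediate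
18 | (5S,6S,7S,8R)-8-chloro-5-hydroxy-6,7-(isopropylidenedioxy)-2-[2-(4-methoxy-3-(methoxymethoxy)phenyl)ethyl]-5,6,7,8-tetrahydro-4H-chromen-4-one | COc1ccc(CCc2cc(=O)c3c(o2)[C@H](Cl)[C@H]4OC(C)(C)O[C@H]4[C@H]3O)cc1OCOC | intermediate
19 | (5S,6S,7S,8R)-8-chloro-5,6,7-trihydroxy-2-[2-(4-methoxy-3-(methoxymethoxy)phenyl)ethyl]-5,6,7,8-tetrahydro-4H-chromen-4-one | COc1ccc(CCc2cc(=O)c3c(o2)[C@H](Cl)[C@@H](O)[C@@H](O)[C@H]3O)cc1OCOC | intermediate
20 | (5S,6S,7S,8R)-8-chloro-5,6,7-trihydroxy-2-[2-(3-hydroxy-4-methoxyphenyl)ethyl]-5,6,7,8-tetrahydro-4H-chromen-4-one | COc1ccc(CCc2cc(=O)c3c(o2)[C@H](Cl)[C@@H](O)[C@@H](O)[C@H]3O)cc1O | target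

**Totals**
Total step count: 13. Longest linear sequence: 12 steps (steps 1, 2 and 4–13 from compound 1; step 3 is a one-step side branch).

**Steps most likely to fail**

Step 8 (key epoxidation). Oxygen transfer to the conjugated, rather electron-poor C7=C8 bond may be slower than vanadium-mediated oxidation of the carbinol back to the ketone, and the Lewis-acidic metal may induce loss of methanol from C5 with aromatisation. The fallback keeps the C6 oxygen as the stereochemical relay but replaces metal-bound oxygen transfer by a tethered halocyclisation. It sets out from 13, which is acylated with Boc2O and catalytic DMAP in MeCN to the C6 tert-butyl carbonate F1. Treatment with IBr in toluene–CH2Cl2 at −80 °C should close the carbonate oxygen onto C7 on the face of O6, with iodine anti at C8, to give the cis-fused iodo cyclic carbonate F2. Methanolysis with K2CO3 in MeOH at 0 °C frees the O7 alkoxide, which displaces the anti iodide and closes the syn epoxy alcohol, so the route is rejoined at 14.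

Step 6 (oxidative dearomatisation). Methanol may capture the oxidised phenol at the ring-fusion carbon C8a (para to O6) or at C7 instead of C5, or the sequence may stall or over-oxidise between the two oxidation stages. The fallback installs the C5 oxygen first by substitution chemistry. It sets out from 10, which is brominated ortho to the phenol with NBS and catalytic i-Pr2NH in CH2Cl2 at 0 °C to give the 5-bromo-6-hydroxychromone F3. Copper-catalysed Ullmann methoxylation (CuI, 3,4,7,8-tetramethyl-1,10-phenanthroline, Cs2CO3, MeOH–toluene, 90 °C) then gives 11, this time isolated. The fallback comes back to the route at 11, which needs only one equivalent of PhI(OAc)2 in MeOH, with ipso capture at the methoxylated carbon, to reach 12.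

Step 7 (CBS reduction). The catalyst may discriminate poorly between the two flanks of the C6 ketone (quaternary ketal carbon against a planar vinyl carbon), and conjugate reduction may compete. The fallback replaces catalyst control by resolution. It sets out from 12, which is reduced with NaBH4/CeCl3 in MeOH at −78 °C to the racemic carbinol F4. Lipase-catalysed acylation (immobilised Candida antarctica lipase B or Burkholderia cepacia lipase, vinyl acetate, MTBE) is expected, by the empirical size rule for lipases, to acylate the 6R enantiomer to the (6R)-acetate F5 and leave the (6S)-carbinol F6, which can be returned to 12 by MnO2 oxidation. After chromatographic separation, mild methanolysis of F5 (K2CO3, MeOH, 0 °C) gives 13, where the route is rejoined; the configuration would be confirmed by Mosher ester analysis.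

**Further compounds**
F1 | step 8 | (6R)-6-(tert-butoxycarbonyloxy)-5,5-dimethoxy-2-[2-(4-methoxy-3-(methoxymethoxy)phenyl)ethyl]-5,6-dihydro-4H-chromen-4-one | COc1ccc(CCc2cc(=O)c3c(o2)C=C[C@@H](OC(=O)OC(C)(C)C)C3(OC)OC)cc1OCOC
F2 | step 8 | (6R,7S,8R)-8-iodo-5,5-dimethoxy-2-[2-(4-methoxy-3-(methoxymethoxy)phenyl)ethyl]-5,6,7,8-tetrahydro-4H-chromen-4-one 6,7-cyclic carbonate | COc1ccc(CCc2cc(=O)c3c(o2)[C@H](I)[C@H]4OC(=O)O[C@H]4C3(OC)OC)cc1OCOC
F3 | step 6 | 5-bromo-6-hydroxy-2-[2-(4-methoxy-3-(methoxymethoxy)phenyl)ethyl]-4H-chromen-4-one | COc1ccc(CCc2cc(=O)c3c(Br)c(O)ccc3o2)cc1OCOC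
F4 | step 7 | racemic 6-hydroxy-5,5-dimethoxy-2-[2-(4-methoxy-3-(methoxymethoxy)phenyl)ethyl]-5,6-dihydro-4H-chromen-4-one | COc1ccc(CCc2cc(=O)c3c(o2)C=CC(O)C3(OC)OC)cc1OCOC
F5 | step 7 | (6R)-6-acetoxy-5,5-dimethoxy-2-[2-(4-methoxy-3-(methoxymethoxy)phenyl)ethyl]-5,6-dihydro-4H-chromen-4-one | COc1ccc(CCc2cc(=O)c3c(o2)C=C[C@@H](OC(C)=O)C3(OC)OC)cc1OCOC
F6 | step 7 | (6S)-6-hydroxy-5,5-dimethoxy-2-[2-(4-methoxy-3-(methoxymethoxy)phenyl)ethyl]-5,6-dihydro-4H-chromen-4-one | COc1ccc(CCc2cc(=O)c3c(o2)C=C[C@H](O)C3(OC)OC)cc1OCOC
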